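**Retrosynthetic overview**
- Daucane numbering is used. Ring B is the cyclopentane C1–C2–C3–C4–C5 and ring A is the cycloheptene C1–C5–C6–C7–C8=C9–C10. C1 carries the angular methyl, C4 the isopropyl carbinol, C6 the anisoate and C10 the acetate.
- The late groups come off first. The acetate derives from Luche reduction of a C10 enone, which derives from allylic oxidation beside C8=C9. The anisoate derives from the 4,6-diol, and the C4 carbinol from isopropylcerium addition to a C4 ketone.
- The plan rests on one feature. With C4 as a ketone, ring B is a cyclopentanone, and cutting C3–C4 leaves a formyl group (C4) on fusion carbon C5 beside a vinyl group (C2=C3) on quaternary C1. This is a 4-pentenal laid on ring A, and rhodium-catalysed hydroacylation closes it.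
- Ring A comes from ring-closing metathesis at C8=C9 of an acyclic triene.
- The C1–C5 bond and both of its stereocentres come from a chelated dianionic ester-enolate Claisen rearrangement of an (E)-allylic β-hydroxy ester. Its C6 carbinol comes from ethyl (R)-4-chloro-3-hydroxybutanoate. Ring order: A, then B.

Key step: step 11

Remark: α denotes the face of H5 and β the face of the C1 methyl. The target is then 1β-Me, 4β-OH, 5α-H, 6α-O-anisoyl, 10β-OAc, that is (1S,4R,5S,6S,10S).

**Step 1**
Reactants: 1 pent-1-en-4-yne; 2 trimethylaluminium; 3 formaldehyde (used as paraformaldehyde)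
Product: 6 (2E)-3-methylhexa-2,5-dien-1-ol, via alkenyldimethylalane 4 (not isolated), via lithium butylalanate 5 (not isolated)
Conditions: Me3Al, Cp2ZrCl2 (20 mol %), CH2Cl2, 0 °C → rt; n-BuLi, hexane/THF, 0 °C; (CH2O)n, rt; aq work-up
Reagents that add atoms: trimethylaluminium C[Al](C)C; formaldehyde C=O
Why: Negishi zirconium-catalysed carboalumination adds methyl and aluminium syn across the terminal alkyne only (the isolated olefin is inert), with methyl on the internal carbon, and the derived alanate is hydroxymethylated with retention, which fixes the E geometry that later defines C1.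

**Step 2**
Reactants: 7 ethyl (3R)-4-chloro-3-hydroxybutanoate
Product: 8 ethyl [(2R)-oxiran-2-yl]acetate
Conditions: Ag2O, DME, reflux
Reagents that add atoms: none
Why: Silver-assisted intramolecular Williamson etherification displaces only the primary chloride, so the carbinol C–O bond (future C6) is untouched, and the non-basic medium avoids isomerisation of the β,γ-epoxy ester to the 4-hydroxycrotonate.

**Step 3**
Reactants: 8 ethyl [(2R)-oxiran-2-yl]acetate; 9 isopropenylmagnesium bromide
Product: 10 ethyl (3S)-3-hydroxy-5-methylhex-5-enoate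
Conditions: CH2=C(CH3)MgBr, CuI (10 mol %), THF, –40 °C; aq NH4Cl
Reagents that add atoms: isopropenylmagnesium bromide C=C(C)[Mg]Br
Why: Copper-catalysed Grignard opening of a terminal epoxide occurs at the unsubstituted carbon and outruns addition to the ester at low temperature, so the C6 stereocentre is retained (R becomes S only through a change of priorities).

**Step 4**
Reactants: 10 ethyl (3S)-3-hydroxy-5-methylhex-5-enoate
Product: 11 (3S)-3-hydroxy-5-methylhex-5-enoic acid
Conditions: LiOH, THF/H2O, 0 °C → rt; then dilute HCl to pH 3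
Reagents that add atoms: lithium hydroxide [Li+].[OH-]
Why: Plain saponification of an ethyl ester under conditions mild enough to avoid dehydration of the β-hydroxy acid and migration of the 1,1-disubstituted olefin.

**Step 5**
Reactants: 11 (3S)-3-hydroxy-5-methylhex-5-enoic acid; 6 (2E)-3-methylhexa-2,5-dien-1-ol
Product: 12 (2E)-3-methylhexa-2,5-dien-1-yl (3S)-3-hydroxy-5-methylhex-5-enoate
Conditions: DCC, DMAP (cat.), CH2Cl2, 0 °C → rt
Reagents that add atoms: none
Why: Steglich esterification in which the unhindered primary allylic alcohol intercepts the activated acid faster than the secondary β-hydroxyl of a second acid molecule, with no change at C6 or at the E olefin.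

**Step 6**
Reactants: 12 (2E)-3-methylhexa-2,5-dien-1-yl (3S)-3-hydroxy-5-methylhex-5-enoate
Product: 14 (2S,3S)-3-hydroxy-5-methyl-2-[(3S)-3-methylhexa-1,5-dien-3-yl]hex-5-enoic acid, via chelated dilithium enolate alkoxide 13 (not isolated)
Conditions: LDA (2.3 equiv), THF, –78 °C → 23 °C, then 45 °C; dilute HCl work-up
Reagents that add atoms: none
Why: Dianionic Ireland-type ester-enolate Claisen rearrangement of a β-hydroxy ester, a known variant: the lithium bridge holds the enolate oxygen cis to C6, the allyl terminus bonds to C5 through a chair on the chelate face opposite the C7 chain (the Fráter–Seebach sense, C5/C6 anti), and with the E olefin C6 and C10 sit equatorial and the C1 methyl axial, so H5 and the methyl end up anti and C4 ends up cis to methyl and trans to vinyl.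

**Step 7**
Reactants: 14 Claisen hydroxy acid
Product: 15 tert-butyldimethylsilyl (2S,3S)-3-[(tert-butyldimethylsilyl)oxy]-5-methyl-2-[(3S)-3-methylhexa-1,5-dien-3-yl]hex-5-enoate
Conditions: TBSOTf (2.5 equiv), 2,6-lutidine, CH2Cl2, 0 °C
Reagents that add atoms: tert-butyldimethylsilyl triflate CC(C)(C)[Si](C)(C)OS(=O)(=O)C(F)(F)F
Why: Silyl triflate silylation covers the hindered C6 hydroxyl and at the same time converts the acid into a silyl ester that the next step reduces, without touching any stereocentre.

**Step 8**
Reactants: 15 bis-silyl compound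
Product: 16 (2R,3S)-3-[(tert-butyldimethylsilyl)oxy]-5-methyl-2-[(3S)-3-methylhexa-1,5-dien-3-yl]hex-5-en-1-ol
Conditions: LiAlH4, Et2O, 0 °C; aqueous NaOH work-up
Reagents that add atoms: none
Why: Hydride reduction of the silyl ester to the primary alcohol, to which the secondary silyl ether and the three isolated olefins are inert (the C5 descriptor changes only by priority).

**Step 9**
Reactants: 16 acyclic triene alcohol
Product: 17 [(1R,2S,7S)-7-[(tert-butyldimethylsilyl)oxy]-2-ethenyl-2,5-dimethylcyclohept-4-en-1-yl]methanol
Conditions: second-generation Grubbs catalyst (H2IMes)(PCy3)Cl2Ru=CHPh (5 mol %), CH2Cl2 (5 mM), reflux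
Reagents that add atoms: none
Why: Ring-closing metathesis in which the catalyst loads on the unhindered allyl terminus (C9) and from there can close productively only onto the methallyl group, giving ring A with the trisubstituted, necessarily Z, C8=C9 olefin, while the vinyl group on quaternary C1 is too hindered to initiate.

**Step 10**
Reactants: 17 cycloheptenylmethanol
Product: 18 (1S,2S,7S)-7-[(tert-butyldimethylsilyl)oxy]-2-ethenyl-2,5-dimethylcyclohept-4-ene-1-carbaldehyde
Conditions: Dess–Martin periodinane, CH2Cl2, 0 °C → rt
Reagents that add atoms: none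
Why: Dess–Martin oxidation converts the hindered primary alcohol into the aldehyde under near-neutral conditions that neither epimerise C5 nor eliminate the β-silyloxy group.

**Step 11**
Reactants: 18 vinyl aldehyde on ring A
Product: 19 (3aS,4S,8aR)-4-[(tert-butyldimethylsilyl)oxy]-6,8a-dimethyl-1,2,3a,4,5,8-hexahydroazulen-3-one (trans-fused hydroazulenone, C4 ketone)
Conditions: [Rh(nbd)(dppe)]BF4 (5 mol %), activated with H2 then purged with Ar, degassed CH2Cl2, 25 °C
Reagents that add atoms: none
Why: This is the known intramolecular hydroacylation of 4-pentenals by cationic rhodium diphosphine catalysts: solvated [Rh(dppe)]+ (monovalent rhodium) inserts into the formyl C4–H bond to give an acyl hydride of trivalent rhodium, the C2=C3 vinyl group binds, hydride passes to C2 so that rhodium holds terminal C3, and reductive elimination from the six-membered acyl-alkyl rhodacycle forms C3–C4. Ring B therefore closes as a five-membered ketone by bonding at the terminal olefin carbon, a formally 5-endo closure that is feasible because the bond is made by reductive elimination from the rhodacycle and not by direct attack. No stereocentre is created, so C1, C5 and C6 are carried through and the trans diequatorial vinyl/formyl pair on ring A becomes the trans ring fusion. The step needs chemoselectivity for the monosubstituted vinyl group over the trisubstituted C8=C9 olefin, which binds rhodium poorly and could react only through a larger bridged metallacycle. It also needs closure to outrun CO extrusion, which the chelating diphosphine and the quaternary C1 favour (angle compression, and no allylic hydrogen for olefin migration). The neutral medium at room temperature leaves the epimerisable C5 and the β-silyloxy group alone.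

**Step 12**
Reactants: 19 hydroazulenone; 20 isopropylmagnesium chloride
Product: 21 (3R,3aS,4S,8aR)-4-[(tert-butyldimethylsilyl)oxy]-6,8a-dimethyl-3-(propan-2-yl)-1,2,3a,4,5,8-hexahydroazulen-3-ol
Conditions: anhydrous CeCl3 (3 equiv), i-PrMgCl (3 equiv), THF, –78 °C; aq NH4Cl
Reagents that add atoms: isopropylmagnesium chloride CC(C)[Mg]Cl
Why: Organocerium 1,2-addition, in which the weakly basic oxophilic reagent adds to the enolisable β-silyloxy ketone instead of deprotonating C5 or transferring hydride, and approaches C4 from the α face that carries only H5 because the β face of ring B is covered by the angular methyl and by C6 with its silyloxy group, so the hydroxyl ends up β (4R).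

**Step 13**
Reactants: 21 silyl ether
Product: 22 jaeschkeanadiol, (3R,3aS,4S,8aR)-6,8a-dimethyl-3-(propan-2-yl)-1,2,3a,4,5,8-hexahydroazulene-3,4-diol
Conditions: TBAF, THF, rt → 45 °C
Reagents that add atoms: none
Why: Fluoride desilylation at a stage where no ester or other base-sensitive group is present, leaving the olefin and all four stereocentres unchanged.

**Step 14**
Reactants: 22 jaeschkeanadiol; 23 4-methoxybenzoyl chloride
Product: 24 jaeschkeanadiol 6-O-(4-methoxybenzoate)
Conditions: 4-MeOC6H4COCl, Et3N, DMAP, CH2Cl2, rt
Reagents that add atoms: 4-methoxybenzoyl chloride COc1ccc(C(=O)Cl)cc1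
Why: DMAP-catalysed acylation selects the secondary equatorial C6 hydroxyl, because the tertiary C4 hydroxyl flanked by the isopropyl group does not acylate under these conditions.

**Step 15**
Reactants: 24 6-anisate
Product: 25 10-oxojaeschkeanadiol 6-O-(4-methoxybenzoate) (C10 ketone conjugated with C8=C9; 1S,4R,5S,6S)
Conditions: CrO3, 3,5-dimethylpyrazole, CH2Cl2, –20 °C
Reagents that add atoms: chromium trioxide O=[Cr](=O)=O
Why: Allylic oxidation with the CrO3·3,5-dimethylpyrazole complex converts the methylene at the CH end of a trisubstituted ring olefin into the β-methyl enone, and here C10 is favoured because its allyl intermediate is the more substituted one and oxygenation at tertiary C8 transposes to C10, while C7 is deactivated by the neighbouring acyloxy carbon C6.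

**Step 16**
Reactants: 25 C10 enone
Product: 26 10β-hydroxyjaeschkeanadiol 6-O-(4-methoxybenzoate) (10S)
Conditions: NaBH4, CeCl3·7H2O, MeOH, –40 °C → 0 °C
Reagents that add atoms: none
Why: Luche reduction gives 1,2-reduction of the enone without touching the ester, and hydride reaches C10 from the α face, anti to the axial methyl on the adjacent quaternary C1, so the new hydroxyl is β (10S).

**Step 17**
Reactants: 26 10β-alcohol; 27 acetic anhydride
Product: 28 target CNP0256979.3, (1S,4R,5S,6S,10S)-10-acetoxy-4-hydroxydauc-8-en-6-yl 4-methoxybenzoate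
Conditions: Ac2O, pyridine, DMAP (cat.), CH2Cl2, 0 °C → rt
Reagents that add atoms: acetic anhydride CC(=O)OC(C)=O
Why: Standard DMAP-catalysed acetylation of the secondary allylic alcohol with retention at C10, the hindered tertiary C4 hydroxyl staying free.

**Compound list**
1 | pent-1-en-4-yne | C=CCC#C | starting material
2 | trimethylaluminium | C[Al](C)C | starting material
3 | formaldehyde (as paraformaldehyde) | C=O | starting material
4 | dimethyl[(1E)-2-methylpenta-1,4-dien-1-yl]alane | C=CC/C(C)=C/[Al](C)C | intermediate
5 | lithium butyldimethyl[(1E)-2-methylpenta-1,4-dien-1-yl]alanate | [Li+].C=CC/C(C)=C/[Al-](C)(C)CCCC | intermediate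
6 | (2E)-3-methylhexa-2,5-dien-1-ol | C=CC/C(C)=C/CO | intermediate
7 | ethyl (3R)-4-chloro-3-hydroxybutanoate | CCOC(=O)C[C@@H](O)CCl | starting material
8 | ethyl [(2R)-oxiran-2-yl]acetate | CCOC(=O)C[C@@H]1CO1 | intermediate
9 | isopropenylmagnesium bromide | C=C(C)[Mg]Br | starting material
10 | ethyl (3S)-3-hydroxy-5-methylhex-5-enoate | CCOC(=O)C[C@@H](O)CC(C)=C | intermediate
11 | (3S)-3-hydroxy-5-methylhex-5-enoic acid | OC(=O)C[C@@H](O)CC(C)=C | intermediate
12 | (2E)-3-methylhexa-2,5-dien-1-yl (3S)-3-hydroxy-5-methylhex-5-enoate | C=CC/C(C)=C/COC(=O)C[C@@H](O)CC(C)=C | intermediate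
13 | chelated dilithium enolate alkoxide of 12 (enolate oxygen cis to C6) | [Li+].[Li+].C=CC/C(C)=C/CO/C([O-])=C/[C@@H]([O-])CC(C)=C | intermediate
14 | (2S,3S)-3-hydroxy-5-methyl-2-[(3S)-3-methylhexa-1,5-dien-3-yl]hex-5-enoic acid | O[C@@H](CC(C)=C)[C@@H](C(=O)O)[C@](C)(C=C)CC=C | intermediate
15 | O-TBS ether TBS ester of 14 | CC(C)(C)[Si](C)(C)O[C@@H](CC(C)=C)[C@@H](C(=O)O[Si](C)(C)C(C)(C)C)[C@](C)(C=C)CC=C | intermediate
16 | (2R,3S)-3-(TBS-oxy)-5-methyl-2-[(3S)-3-methylhexa-1,5-dien-3-yl]hex-5-en-1-ol | CC(C)(C)[Si](C)(C)O[C@@H](CC(C)=C)[C@@H](CO)[C@](C)(C=C)CC=C | intermediate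
17 | [(1R,2S,7S)-7-(TBS-oxy)-2-ethenyl-2,5-dimethylcyclohept-4-en-1-yl]methanol | CC(C)(C)[Si](C)(C)O[C@H]1CC(C)=CC[C@@](C)(C=C)[C@@H]1CO | intermediate
18 | (1S,2S,7S)-7-(TBS-oxy)-2-ethenyl-2,5-dimethylcyclohept-4-ene-1-carbaldehyde | CC(C)(C)[Si](C)(C)O[C@H]1CC(C)=CC[C@@](C)(C=C)[C@@H]1C=O | intermediate
19 | (3aS,4S,8aR)-4-(TBS-oxy)-6,8a-dimethyl-1,2,3a,4,5,8-hexahydroazulen-3-one | CC(C)(C)[Si](C)(C)O[C@H]1CC(C)=CC[C@@]2(C)CCC(=O)[C@H]12 | intermediate
20 | isopropylmagnesium chloride | CC(C)[Mg]Cl | starting material
21 | jaeschkeanadiol 6-O-TBS ether | CC(C)(C)[Si](C)(C)O[C@H]1CC(C)=CC[C@@]2(C)CC[C@@](O)(C(C)C)[C@H]12 | intermediate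
22 | jaeschkeanadiol | O[C@H]1CC(C)=CC[C@@]2(C)CC[C@@](O)(C(C)C)[C@H]12 | intermediate
23 | 4-methoxybenzoyl chloride | COc1ccc(C(=O)Cl)cc1 | starting material
24 | jaeschkeanadiol 6-O-(4-methoxybenzoate) | COc1ccc(C(=O)O[C@H]2CC(C)=CC[C@@]3(C)CC[C@@](O)(C(C)C)[C@H]23)cc1 | intermediate
25 | 10-oxojaeschkeanadiol 6-O-(4-methoxybenzoate) | COc1ccc(C(=O)O[C@H]2CC(C)=CC(=O)[C@@]3(C)CC[C@@](O)(C(C)C)[C@H]23)cc1 | intermediate
26 | 10β-hydroxyjaeschkeanadiol 6-O-(4-methoxybenzoate) | COc1ccc(C(=O)O[C@H]2CC(C)=C[C@H](O)[C@@]3(C)CC[C@@](O)(C(C)C)[C@H]23)cc1 | intermediate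
27 | acetic anhydride | CC(=O)OC(C)=O | starting material
28 | CNP0256979.3 | COc1ccc(C(=O)O[C@H]2CC(C)=C[C@H](OC(C)=O)[C@@]3(C)CC[C@@](O)(C(C)C)[C@H]23)cc1 | target

**Step count**
Total: 17 steps. Longest linear sequence: 16 steps (7 → 28, steps 2–17). Step 1 is the side branch.

**Steps most likely to fail**

1. **Step 11.** CO extrusion from the acyl rhodium hydride may outpace olefin insertion. This would cause decarbonylation of the substrate and a build-up of inactive rhodium carbonyl. Closure may also be slow because the trans diequatorial geometry strains the metallacycle.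
   - The fallback sets out from 18 and returns at 19. It builds ring B by olefin metathesis instead of C–H activation.
   - Vinylmagnesium bromide (THF, –78 °C) adds to 18 to give the divinyl allylic alcohol F1. Either C4 epimer serves, so that centre is left undefined.
   - The second-generation Grubbs catalyst closes the cyclopentenol F2. The internal carbon of the new vinyl group takes the place of C3.
   - Dess–Martin oxidation gives the cyclopentenone F3.
   - Conjugate reduction with [(Ph3P)CuH]6 (toluene, rt) saturates C2=C3 and gives 19.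

2. **Step 6.** Facial or chair/boat selectivity may erode. The lithium enolate may also decompose by loss of alkoxide before the hindered trisubstituted terminus has reacted.
   - The fallback sets out from 12 and returns at 16. It replaces substrate chelate control by reagent control on a protected substrate.
   - TBSOTf and 2,6-lutidine convert 12 into the silyl ether ester F4.
   - The boron enolate is formed with iPr2NEt in CH2Cl2 at –78 °C and the C2-symmetric 2-bromo-1,3-bis(arylsulfonyl)-4,5-diphenyl-1,3,2-diazaborolidine. The enantiomer is chosen to match the face already preferred by C6. These conditions give the enolate geometry with oxygen cis to C6.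
   - The enolate rearranges at –20 °C to the silyloxy acid F5.
   - LiAlH4 reduces F5 to 16.

3. **Step 15.** Site selectivity among the three allylic positions (C10, C7 and the C8 methyl) may be poor, or conversion may be incomplete at the neopentyl C10.
   - The fallback sets out from 24 and returns at 25. It fixes the site by a regiospecific sequence. The new centres at C8 and C9 are destroyed again, so they are left undefined.
   - mCPBA gives the 8,9-epoxide F6.
   - PhSeNa, made from (PhSe)2 and NaBH4 in EtOH, opens the epoxide at the less substituted C9 to give the hydroxy selenide F7.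
   - H2O2 gives the selenoxide F8. Its syn elimination can only run towards C10 and gives the tertiary allylic alcohol F9 (C8–OH, C9=C10).
   - Babler–Dauben oxidative transposition with pyridinium chlorochromate, [C5H5NH][CrO3Cl], in CH2Cl2 delivers enone 25.

**Further compounds**
F1 | step 11 | 1-[(1R,2S,7S)-7-(TBS-oxy)-2-ethenyl-2,5-dimethylcyclohept-4-en-1-yl]prop-2-en-1-ol (C4 epimers) | CC(C)(C)[Si](C)(C)O[C@H]1CC(C)=CC[C@@](C)(C=C)[C@@H]1C(O)C=C
F2 | step 11 | 4-(TBS-oxy)-6,8a-dimethyl-3,3a,4,5,8,8a-hexahydroazulen-3-ol (C2=C3 cyclopentenol, C4 epimers) | CC(C)(C)[Si](C)(C)O[C@H]1CC(C)=CC[C@@]2(C)C=CC(O)[C@H]12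
F3 | step 11 | 4-(TBS-oxy)-6,8a-dimethyl-3a,4,5,8-tetrahydroazulen-3(8aH)-one (C2=C3 cyclopentenone) | CC(C)(C)[Si](C)(C)O[C@H]1CC(C)=CC[C@@]2(C)C=CC(=O)[C@H]12
F4 | step 6 | (2E)-3-methylhexa-2,5-dien-1-yl (3S)-3-(TBS-oxy)-5-methylhex-5-enoate | C=CC/C(C)=C/COC(=O)C[C@@H](O[Si](C)(C)C(C)(C)C)CC(C)=C
F5 | step 6 | (2S,3S)-3-(TBS-oxy)-5-methyl-2-[(3S)-3-methylhexa-1,5-dien-3-yl]hex-5-enoic acid | CC(C)(C)[Si](C)(C)O[C@@H](CC(C)=C)[C@@H](C(=O)O)[C@](C)(C=C)CC=C
F6 | step 15 | 8,9-epoxyjaeschkeanadiol 6-O-(4-methoxybenzoate) | COc1ccc(C(=O)O[C@H]2CC3(C)OC3C[C@@]4(C)CC[C@@](O)(C(C)C)[C@H]24)cc1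
F7 | step 15 | 8-hydroxy-9-(phenylselanyl) derivative of 24 | COc1ccc(C(=O)O[C@H]2CC(C)(O)C([Se]c3ccccc3)C[C@@]4(C)CC[C@@](O)(C(C)C)[C@H]24)cc1
F8 | step 15 | selenoxide of F7 | COc1ccc(C(=O)O[C@H]2CC(C)(O)C([Se](=O)c3ccccc3)C[C@@]4(C)CC[C@@](O)(C(C)C)[C@H]24)cc1
F9 | step 15 | 8-hydroxydauc-9-ene tertiary allylic alcohol 6-O-(4-methoxybenzoate) | COc1ccc(C(=O)O[C@H]2CC(C)(O)C=C[C@@]3(C)CC[C@@](O)(C(C)C)[C@H]23)cc1
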